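**Retrosynthetic overview**

1. The target is (2S)-5-hydroxy-6,7,3',4'-tetramethoxyflavanone 7. Its free 5-OH is unmasked last, from the 5-methyl ether of flavanone 6, by chelation to the C4 carbonyl.
2. The key disconnection is O1–C2 of the pyranone ring (O1, C2, C3, C4, C4a, C8a). This retro-oxa-Michael step mirrors the chalcone-to-flavanone step of flavonoid biosynthesis and leads to the achiral 2'-hydroxychalcone-type alkylidene 4, which carries a temporary tert-butyl ester on C3.
3. Enabling feature: the phenol oxygen O1 on C8a is ortho to the C4 carbonyl and 1,5 to the enone carbon C2. C3 is α to C4=O, so a carboxylate placed there activates C2, gives a catalyst a two-point handle and leaves later as CO2. Ring A has only this one free ortho oxygen, so the closure is regiochemically unambiguous.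
4. Alkylidene 4 comes from Knoevenagel condensation (C2=C3) of β-keto ester 2 with veratraldehyde 3; 2 comes from C-carboxylation of the commercial acetophenone 1.
5. Ring order: rings A and B are purchased; ring C is the only ring built and is closed last, in step 3.

Key step: step 3

Assumption: the bifunctional thiourea used is whichever of the quinidine- and quinine-derived pseudoenantiomers delivers the 2S series.

**Route**

Step 1
Reactants: 1 1-(6-hydroxy-2,3,4-trimethoxyphenyl)ethan-1-one
Product: 2 tert-butyl 3-(6-hydroxy-2,3,4-trimethoxyphenyl)-3-oxopropanoate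
Conditions: LiHMDS (3.1 equiv), THF, −78 °C; Boc2O (1.05 equiv), −78 → −20 °C; cold 1 M HCl
Reagents that add atoms: di-tert-butyl dicarbonate (Boc2O), CC(C)(C)OC(=O)OC(=O)OC(C)(C)C
Why: Claisen-type C-acylation of the phenoxide/enolate dianion of the aryl methyl ketone with Boc2O should give the β-keto ester, because any aryl carbonate formed on oxygen is passed on to the enolate carbon by a Baker–Venkataraman-type O-to-C shift and the third equivalent of base stores the product as its enolate.

Step 2
Reactants: 2 tert-butyl 3-(6-hydroxy-2,3,4-trimethoxyphenyl)-3-oxopropanoate; 3 3,4-dimethoxybenzaldehyde (veratraldehyde)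
Product: 4 tert-butyl (E)-3-(3,4-dimethoxyphenyl)-2-(6-hydroxy-2,3,4-trimethoxybenzoyl)prop-2-enoate
Conditions: piperidine (0.1 equiv), AcOH (0.1 equiv), 4 Å MS, toluene, rt; rapid chromatography or crystallisation to a single geometric isomer
Reagents that add atoms: none
Why: Knoevenagel condensation of the 1,3-dicarbonyl compound with a non-enolisable aldehyde under piperidinium acetate catalysis with removal of water should give the alkylidene, expected mainly as the E isomer (aryl cis to the twisted aroyl group), while the hydrogen-bonded phenol should not add at room temperature without bifunctional activation.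

Step 3
Reactants: 4 tert-butyl (E)-3-(3,4-dimethoxyphenyl)-2-(6-hydroxy-2,3,4-trimethoxybenzoyl)prop-2-enoate
Product: 6 (2S)-2-(3,4-dimethoxyphenyl)-5,6,7-trimethoxychroman-4-one, via cyclised tert-butyl 3-carboxylate 5 (not isolated)
Conditions: quinidine- or quinine-derived 3,5-bis(trifluoromethyl)phenyl thiourea (10 mol%; pseudoenantiomer chosen for the (2S)-flavanone), toluene, −25 °C; then TsOH·H2O (0.5 equiv), 80 °C
Reagents that add atoms: none
Why: The thiourea N–H bonds hold the 1,3-dicarbonyl unit (C4=O and the ester C=O) while the quinuclidine nitrogen activates the C8a phenol, whose oxygen adds to C2 in an intramolecular oxa-Michael reaction that copies the chalcone-isomerase step of flavonoid biosynthesis; acid then cleaves the tert-butyl ester to isobutene and a β-keto acid that loses CO2. The closest known reaction type is the cinchona-thiourea-catalysed cyclisation of alkylidene β-keto esters of 2-hydroxyaryl ketones to flavanone-3-carboxylates with acidic decarboxylation in the same flask. The pyranone ring closes by O1–C2 bond formation in the 6-endo-trig mode. C2 is the only stereocentre and is set by the catalyst, which binds acceptor and phenol in one chiral pocket and delivers oxygen to one enantiotopic face of C2, whereas C3 is epimerisable and is erased by the decarboxylation. The step needs enantioface selectivity and a single ring-closing oxygen: the second ortho oxygen of ring A is a methyl ether, so only the C8a phenol can close, and the ester is removed under acid because base would reopen the ring by retro-oxa-Michael reaction and racemise C2.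

Step 4
Reactants: 6 (2S)-2-(3,4-dimethoxyphenyl)-5,6,7-trimethoxychroman-4-one
Product: 7 (2S)-2-(3,4-dimethoxyphenyl)-5-hydroxy-6,7-dimethoxychroman-4-one
Conditions: BCl3 (1.0 M in CH2Cl2, 1.5 equiv), CH2Cl2, −78 → −20 °C; then H2O, 0 °C
Reagents that add atoms: none
Why: Chelation-controlled aryl methyl ether cleavage should remove only the 5-methyl group, because BCl3 bridges the C4 carbonyl and the peri 5-methoxy oxygen in a six-membered chelate, the other four methoxy groups have no neighbouring carbonyl, and the low temperature and absence of base should leave C2 untouched.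

**Compound list**

1 | 1-(6-hydroxy-2,3,4-trimethoxyphenyl)ethan-1-one | CC(=O)c1c(O)cc(OC)c(OC)c1OC | starting material
2 | tert-butyl 3-(6-hydroxy-2,3,4-trimethoxyphenyl)-3-oxopropanoate | CC(C)(C)OC(=O)CC(=O)c1c(O)cc(OC)c(OC)c1OC | intermediate
3 | 3,4-dimethoxybenzaldehyde (veratraldehyde) | COc1ccc(C=O)cc1OC | starting material
4 | tert-butyl (E)-3-(3,4-dimethoxyphenyl)-2-(6-hydroxy-2,3,4-trimethoxybenzoyl)prop-2-enoate | COc1ccc(/C=C(/C(=O)OC(C)(C)C)C(=O)c2c(O)cc(OC)c(OC)c2OC)cc1OC | intermediate
5 | tert-butyl (2S,3R)-2-(3,4-dimethoxyphenyl)-5,6,7-trimethoxy-4-oxochromane-3-carboxylate (trans; C3 epimerisable, not isolated) | COc1ccc([C@@H]2[C@@H](C(=O)OC(C)(C)C)C(=O)c3c(cc(OC)c(OC)c3OC)O2)cc1OC | intermediate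
6 | (2S)-2-(3,4-dimethoxyphenyl)-5,6,7-trimethoxychroman-4-one | COc1ccc([C@@H]2CC(=O)c3c(cc(OC)c(OC)c3OC)O2)cc1OC | intermediate
7 | (2S)-2-(3,4-dimethoxyphenyl)-5-hydroxy-6,7-dimethoxychroman-4-one | COc1ccc([C@@H]2CC(=O)c3c(cc(OC)c(OC)c3O)O2)cc1OC | target

**Totals**

Total step count: 4. Longest linear sequence: 4 steps (1 → 2 → 4 → 6 → 7).

**Steps most likely to fail**

Step 3. The oxygen delivery may show poor facial selectivity, because the ortho-methoxy group twists the aroyl group and may loosen the two-point hydrogen bonding. Configuration may also be partly lost by acid-promoted ring opening and reclosure during the hot decarboxylation. The fallback is a resolution; it sets out from 1 and 3 and comes back at 6. Claisen–Schmidt condensation of 1 with 3 (KOH, EtOH, rt) should give the chalcone (E)-3-(3,4-dimethoxyphenyl)-1-(6-hydroxy-2,3,4-trimethoxyphenyl)prop-2-en-1-one F1. Base-mediated oxa-Michael closure (NaOAc, EtOH, reflux) should give the racemic flavanone rac-2-(3,4-dimethoxyphenyl)-5,6,7-trimethoxychroman-4-one F2. Preparative chromatography on a chiral stationary phase then separates 6 from its mirror image (2R)-2-(3,4-dimethoxyphenyl)-5,6,7-trimethoxychroman-4-one F3, which is returned to F2 by brief base treatment (ring opening and reclosure) and separated again.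

Step 4. Configuration may be lost through Lewis-acid-assisted opening of the benzylic C2–O1 bond, which the 4'-methoxy group favours. A second methyl ether may also be cleaved once the first boron chelate has formed. The fallback carries the 5-oxygen as a benzyl ether that is released under neutral conditions; it sets out from 1 and comes back at 7.
- Tosylation of 1 (TsCl, K2CO3, acetone) should give 2-acetyl-3,4,5-trimethoxyphenyl 4-methylbenzenesulfonate F4.
- BCl3 (CH2Cl2, 0 °C) then removes the methyl group ortho to the acetyl group, before any stereocentre exists, to give 2-acetyl-3-hydroxy-4,5-dimethoxyphenyl 4-methylbenzenesulfonate F5.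
- Benzylation (BnBr, K2CO3, DMF, 60 °C) should give 2-acetyl-3-(benzyloxy)-4,5-dimethoxyphenyl 4-methylbenzenesulfonate F6.
- KOH in MeOH/H2O at reflux cleaves the sulfonate to 1-[2-(benzyloxy)-6-hydroxy-3,4-dimethoxyphenyl]ethan-1-one F7.
- The chemistry of steps 1 to 3 is then repeated. This should give tert-butyl 3-[2-(benzyloxy)-6-hydroxy-3,4-dimethoxyphenyl]-3-oxopropanoate F8, then the alkylidene tert-butyl (E)-2-[2-(benzyloxy)-6-hydroxy-3,4-dimethoxybenzoyl]-3-(3,4-dimethoxyphenyl)prop-2-enoate F9. Cyclisation gives the ester tert-butyl (2S,3R)-5-(benzyloxy)-2-(3,4-dimethoxyphenyl)-6,7-dimethoxy-4-oxochromane-3-carboxylate F10, which is not isolated, and decarboxylation gives (2S)-5-(benzyloxy)-2-(3,4-dimethoxyphenyl)-6,7-dimethoxychroman-4-one F11.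
- Hydrogenolysis (H2, Pd/C, EtOAc, rt) should then give 7.

Step 1. The dianion may be acylated on the phenoxide oxygen or twice, or the amide base may consume the dicarbonate, instead of clean C-acylation. The fallback separates the two events; it sets out from 1 and comes back at 2. O-acylation of 1 (Boc2O, Et3N, DMAP cat., CH2Cl2, rt) should give 2-acetyl-3,4,5-trimethoxyphenyl tert-butyl carbonate F12. LiHMDS (2.2 equiv, THF, −78 → 0 °C) then forms the ketone enolate, which takes over the carboxyl group in a Baker–Venkataraman rearrangement to give 2.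

**Further compounds**

F1 | step 3 | (E)-3-(3,4-dimethoxyphenyl)-1-(6-hydroxy-2,3,4-trimethoxyphenyl)prop-2-en-1-one | COc1ccc(/C=C/C(=O)c2c(O)cc(OC)c(OC)c2OC)cc1OC
F2 | step 3 | rac-2-(3,4-dimethoxyphenyl)-5,6,7-trimethoxychroman-4-one | COc1ccc(C2CC(=O)c3c(cc(OC)c(OC)c3OC)O2)cc1OC
F3 | step 3 | (2R)-2-(3,4-dimethoxyphenyl)-5,6,7-trimethoxychroman-4-one | COc1ccc([C@H]2CC(=O)c3c(cc(OC)c(OC)c3OC)O2)cc1OC
F4 | step 4 | 2-acetyl-3,4,5-trimethoxyphenyl 4-methylbenzenesulfonate | CC(=O)c1c(OS(=O)(=O)c2ccc(C)cc2)cc(OC)c(OC)c1OC
F5 | step 4 | 2-acetyl-3-hydroxy-4,5-dimethoxyphenyl 4-methylbenzenesulfonate | CC(=O)c1c(OS(=O)(=O)c2ccc(C)cc2)cc(OC)c(OC)c1O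
F6 | step 4 | 2-acetyl-3-(benzyloxy)-4,5-dimethoxyphenyl 4-methylbenzenesulfonate | CC(=O)c1c(OS(=O)(=O)c2ccc(C)cc2)cc(OC)c(OC)c1OCc3ccccc3
F7 | step 4 | 1-[2-(benzyloxy)-6-hydroxy-3,4-dimethoxyphenyl]ethan-1-one | CC(=O)c1c(O)cc(OC)c(OC)c1OCc2ccccc2
F8 | step 4 | tert-butyl 3-[2-(benzyloxy)-6-hydroxy-3,4-dimethoxyphenyl]-3-oxopropanoate | CC(C)(C)OC(=O)CC(=O)c1c(O)cc(OC)c(OC)c1OCc2ccccc2
F9 | step 4 | tert-butyl (E)-2-[2-(benzyloxy)-6-hydroxy-3,4-dimethoxybenzoyl]-3-(3,4-dimethoxyphenyl)prop-2-enoate | COc1ccc(/C=C(/C(=O)OC(C)(C)C)C(=O)c2c(O)cc(OC)c(OC)c2OCc3ccccc3)cc1OC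
F10 | step 4 | tert-butyl (2S,3R)-5-(benzyloxy)-2-(3,4-dimethoxyphenyl)-6,7-dimethoxy-4-oxochromane-3-carboxylate | COc1ccc([C@@H]2[C@@H](C(=O)OC(C)(C)C)C(=O)c3c(cc(OC)c(OC)c3OCc4ccccc4)O2)cc1OC
F11 | step 4 | (2S)-5-(benzyloxy)-2-(3,4-dimethoxyphenyl)-6,7-dimethoxychroman-4-one | COc1ccc([C@@H]2CC(=O)c3c(cc(OC)c(OC)c3OCc4ccccc4)O2)cc1OC
F12 | step 1 | 2-acetyl-3,4,5-trimethoxyphenyl tert-butyl carbonate | CC(=O)c1c(OC(=O)OC(C)(C)C)cc(OC)c(OC)c1OC
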